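**Strategy.** The route rests on disconnecting the C2–C3 bond of ring C. In the target, C2 is a benzylic CH flanked by O1 and ring B, and C3 lies alpha to the C4 ketone. A carbenoid at C3 can therefore insert into a C–H bond of an O1–CH2–ring B ether. One operation, a dirhodium-catalysed enantioselective 1,6-C–H insertion, closes ring C, forms C2–C3 and sets the lone stereocenter (2R). The precursor is a fully silylated aryl diazomethyl ketone: ring A carries the diazoacetyl group, ring B is attached only through the O1–CH2 ether, and all three prenyl groups are already in place. Fluoride deprotection ends the synthesis.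

Key step: step 9

Assumption: Rh2(S-PTTL)4 is taken as the catalyst antipode that delivers 2R; if the sense of induction proves opposite, its mirror image Rh2(R-PTTL)4 is used in the same way.

Abbreviations: prenyl = 3-methylbut-2-en-1-yl; TIPS = triisopropylsilyl; p-ABSA = 4-acetamidobenzenesulfonyl azide. Flavanone numbering is used: ring C is O1, C2, C3, C4; ring A is C4a to C8a; ring B is primed.

**Step 1**
Reactants: 1 2,4,6-trihydroxyacetophenone; 2 prenyl bromide
Product: 3 1-[2,4,6-trihydroxy-3-prenylphenyl]ethanone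
Conditions: prenyl bromide (1 equiv), DBU, THF, 0 °C to rt
Reagents that add atoms: prenyl bromide (2), CC(C)=CCBr
Why: The strongly enolised phloroacetophenone anion is alkylated at ring carbon by the allylic bromide (nuclear C-prenylation of a phloroglucinol); the two free ring positions are equivalent, so only one mono-prenyl isomer can form, and one equivalent of bromide limits dialkylation.

**Step 2**
Reactants: 3 1-[2,4,6-trihydroxy-3-prenylphenyl]ethanone
Product: 4 1-[2,6-dihydroxy-3-prenyl-4-(triisopropylsilyloxy)phenyl]ethanone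
Conditions: TIPSCl (1.05 equiv), imidazole, DMF, 0 °C
Reagents that add atoms: triisopropylsilyl chloride, CC(C)[Si](Cl)(C(C)C)C(C)C
Why: The para hydroxyl is the most acidic and the only one not tied up in the hydrogen bond to the acetyl oxygen, so one equivalent of the bulky silyl chloride should silylate it selectively (imidazole-mediated phenol silylation).

**Step 3**
Reactants: 5 4-hydroxybenzaldehyde; 2 prenyl bromide
Product: 6 4-hydroxy-3,5-diprenylbenzaldehyde
Conditions: prenyl bromide (2.5 equiv), aq KOH, 0 °C to rt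
Reagents that add atoms: prenyl bromide (2), CC(C)=CCBr
Why: In water the phenoxide oxygen is shielded by hydrogen bonding, which steers the allylic bromide to ring carbon, and with the para position blocked by the formyl group both ortho positions are alkylated (ortho C-prenylation of a phenoxide).

**Step 4**
Reactants: 6 4-hydroxy-3,5-diprenylbenzaldehyde
Product: 7 3,5-diprenyl-4-(triisopropylsilyloxy)benzaldehyde
Conditions: TIPSOTf, 2,6-lutidine, CH2Cl2, 0 °C
Reagents that add atoms: triisopropylsilyl trifluoromethanesulfonate, CC(C)[Si](OS(=O)(=O)C(F)(F)F)(C(C)C)C(C)C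
Why: The silyl triflate with a hindered pyridine base silylates even a phenol flanked by two ortho alkyl groups (silyl triflate O-silylation), and the aldehyde has no enolisable hydrogen.

**Step 5**
Reactants: 7 3,5-diprenyl-4-(triisopropylsilyloxy)benzaldehyde
Product: 8 [3,5-diprenyl-4-(triisopropylsilyloxy)phenyl]methanol
Conditions: NaBH4, MeOH, 0 °C
Reagents that add atoms: none
Why: Borohydride reduces the aromatic aldehyde to the benzylic alcohol without touching the trisubstituted alkenes or the aryl silyl ether (hydride reduction).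

**Step 6**
Reactants: 4 1-[2,6-dihydroxy-3-prenyl-4-(triisopropylsilyloxy)phenyl]ethanone; 8 [3,5-diprenyl-4-(triisopropylsilyloxy)phenyl]methanol
Product: 9 1-{2-hydroxy-3-prenyl-4-(triisopropylsilyloxy)-6-[3,5-diprenyl-4-(triisopropylsilyloxy)benzyloxy]phenyl}ethanone
Conditions: PPh3, DIAD, THF, 0 °C to rt
Reagents that add atoms: none
Why: In this Mitsunobu etherification the acidic phenol of 4 displaces the activated primary benzylic alcohol; the hydroxyl next to the unsubstituted ring carbon is far more accessible than the one wedged between the acetyl and prenyl groups, the neutral conditions spare the aryl silyl ethers, and using the alcohol directly avoids a labile electron-rich benzyl bromide.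

**Step 7**
Reactants: 9 1-{2-hydroxy-3-prenyl-4-(triisopropylsilyloxy)-6-[3,5-diprenyl-4-(triisopropylsilyloxy)benzyloxy]phenyl}ethanone
Product: 10 1-{2-[3,5-diprenyl-4-(triisopropylsilyloxy)benzyloxy]-5-prenyl-4,6-bis(triisopropylsilyloxy)phenyl}ethanone
Conditions: TIPSOTf, 2,6-lutidine, CH2Cl2, 0 °C to rt
Reagents that add atoms: triisopropylsilyl trifluoromethanesulfonate, CC(C)[Si](OS(=O)(=O)C(F)(F)F)(C(C)C)C(C)C
Why: The very reactive silyl triflate should capture the remaining hindered, hydrogen-bonded phenol faster than the weak base enolises the doubly ortho-substituted ketone (silyl triflate O-silylation); TIPS is chosen here because it has no C–H alpha to oxygen and is too bulky to migrate to the enolate oxygen in step 8.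

**Step 8**
Reactants: 10 1-{2-[3,5-diprenyl-4-(triisopropylsilyloxy)benzyloxy]-5-prenyl-4,6-bis(triisopropylsilyloxy)phenyl}ethanone
Product: 12 2-diazo-1-{2-[3,5-diprenyl-4-(triisopropylsilyloxy)benzyloxy]-5-prenyl-4,6-bis(triisopropylsilyloxy)phenyl}ethanone, via trifluoroacetyl diketone 11 (not isolated)
Conditions: LiN(SiMe3)2, THF, −78 °C; CF3CO2CH2CF3; 5% aq HCl work-up; then p-ABSA, Et3N, H2O, MeCN, rt
Reagents that add atoms: 4-acetamidobenzenesulfonyl azide, CC(=O)Nc1ccc(cc1)S(=O)(=O)N=[N+]=[N-] (gives the diazo nitrogens of 12); 2,2,2-trifluoroethyl trifluoroacetate, O=C(OCC(F)(F)F)C(F)(F)F (its CF3CO group is carried only in 11)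
Why: Kinetic lithium enolate formation and Claisen condensation with the trifluoroacetate turn the methyl group into a 1,3-diketone, which accepts the diazo group from the sulfonyl azide and then loses the trifluoroacetyl group to the sulfonamide nitrogen (deacylative Regitz diazo transfer), a standard entry to terminal diazoketones from methyl ketones that avoids diazomethane.

**Step 9**
Reactants: 12 2-diazo-1-{2-[3,5-diprenyl-4-(triisopropylsilyloxy)benzyloxy]-5-prenyl-4,6-bis(triisopropylsilyloxy)phenyl}ethanone
Product: 13 (2R)-6,3',5'-triprenyl-5,7,4'-tris(triisopropylsilyloxy)flavanone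
Conditions: Rh2(S-PTTL)4 (dirhodium tetrakis[N-phthaloyl-(S)-tert-leucinate], 2 mol %), CH2Cl2, 0 °C, slow addition of 12
Reagents that add atoms: none
Why: Rh2(S-PTTL)4 expels N2 from 12 to give an electrophilic carbenoid on divalent rhodium at C3, next to the C4 ketone, which inserts into one C–H bond of the O1–CH2–ring B methylene through a concerted, asynchronous three-centre transition state with hydride-like transfer, forming C2–C3. The closest known reaction type is the intramolecular C–H insertion of ortho-alkoxyaryl alpha-diazoketones to 2-substituted chroman-4-ones under chiral dirhodium carboxylate catalysis. Ring C closes as a six-membered ring by 1,6-insertion (C3 onto C2–H; ring atoms C3, C4, C4a, C8a, O1, C2), the 1,5-position being O1, which carries no hydrogen. C2 is the only new stereocenter and is set by the catalyst alone: the chiral phthalimido-tert-leucinate ligands differentiate the two enantiotopic benzylic hydrogens, and the catalyst antipode is chosen for 2R. The step needs insertion to win over oxonium ylide formation at O1 with Stevens benzyl shift, over attack at the alkenes and over O–H or O–Si chemistry; the substrate secures this because the C–H bond is activated twice (by O1 and by the electron-rich silyloxyaryl ring B), the C6 prenyl group is meta to the carbenoid arm and cannot reach it, the ring B alkenes could react only through a macrocycle, and the silyl ethers offer no C–H alpha to oxygen while the bulky group shields O5. The medium is neutral and aprotic, so the C2 center should not epimerise through ring opening.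

**Step 10**
Reactants: 13 (2R)-6,3',5'-triprenyl-5,7,4'-tris(triisopropylsilyloxy)flavanone
Product: 14 (2R)-5,7,4'-trihydroxy-6,3',5'-triprenylflavanone (CNP0268011.1)
Conditions: HF·pyridine, excess pyridine, THF, 0 °C to rt
Reagents that add atoms: none
Why: Fluoride cleaves the three aryl O–Si bonds (fluoride desilylation), and the pyridine-buffered, weakly acidic medium avoids both phenoxide-triggered ring opening to the chalcone, which would racemise C2, and acid-catalysed cyclisation of the ortho-prenyl phenols to chromans.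

**Compound list**
1 | 2,4,6-trihydroxyacetophenone | CC(=O)c1c(O)cc(O)cc1O | starting material
2 | prenyl bromide (1-bromo-3-methylbut-2-ene) | CC(C)=CCBr | starting material
3 | 1-[2,4,6-trihydroxy-3-prenylphenyl]ethanone | CC(=O)c1c(O)cc(O)c(CC=C(C)C)c1O | intermediate
4 | 1-[2,6-dihydroxy-3-prenyl-4-(triisopropylsilyloxy)phenyl]ethanone | CC(=O)c1c(O)cc(O[Si](C(C)C)(C(C)C)C(C)C)c(CC=C(C)C)c1O | intermediate
5 | 4-hydroxybenzaldehyde | O=Cc1ccc(O)cc1 | starting material
6 | 4-hydroxy-3,5-diprenylbenzaldehyde | O=Cc1cc(CC=C(C)C)c(O)c(CC=C(C)C)c1 | intermediate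
7 | 3,5-diprenyl-4-(triisopropylsilyloxy)benzaldehyde | O=Cc1cc(CC=C(C)C)c(O[Si](C(C)C)(C(C)C)C(C)C)c(CC=C(C)C)c1 | intermediate
8 | [3,5-diprenyl-4-(triisopropylsilyloxy)phenyl]methanol | OCc1cc(CC=C(C)C)c(O[Si](C(C)C)(C(C)C)C(C)C)c(CC=C(C)C)c1 | intermediate
9 | 1-{2-hydroxy-3-prenyl-4-(triisopropylsilyloxy)-6-[3,5-diprenyl-4-(triisopropylsilyloxy)benzyloxy]phenyl}ethanone | CC(=O)c1c(OCc2cc(CC=C(C)C)c(O[Si](C(C)C)(C(C)C)C(C)C)c(CC=C(C)C)c2)cc(O[Si](C(C)C)(C(C)C)C(C)C)c(CC=C(C)C)c1O | intermediate
10 | 1-{2-[3,5-diprenyl-4-(triisopropylsilyloxy)benzyloxy]-5-prenyl-4,6-bis(triisopropylsilyloxy)phenyl}ethanone | CC(=O)c1c(OCc2cc(CC=C(C)C)c(O[Si](C(C)C)(C(C)C)C(C)C)c(CC=C(C)C)c2)cc(O[Si](C(C)C)(C(C)C)C(C)C)c(CC=C(C)C)c1O[Si](C(C)C)(C(C)C)C(C)C | intermediate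
11 | 4,4,4-trifluoro-1-{2-[3,5-diprenyl-4-(triisopropylsilyloxy)benzyloxy]-5-prenyl-4,6-bis(triisopropylsilyloxy)phenyl}butane-1,3-dione | FC(F)(F)C(=O)CC(=O)c1c(OCc2cc(CC=C(C)C)c(O[Si](C(C)C)(C(C)C)C(C)C)c(CC=C(C)C)c2)cc(O[Si](C(C)C)(C(C)C)C(C)C)c(CC=C(C)C)c1O[Si](C(C)C)(C(C)C)C(C)C | intermediate
12 | 2-diazo-1-{2-[3,5-diprenyl-4-(triisopropylsilyloxy)benzyloxy]-5-prenyl-4,6-bis(triisopropylsilyloxy)phenyl}ethanone | [N-]=[N+]=CC(=O)c1c(OCc2cc(CC=C(C)C)c(O[Si](C(C)C)(C(C)C)C(C)C)c(CC=C(C)C)c2)cc(O[Si](C(C)C)(C(C)C)C(C)C)c(CC=C(C)C)c1O[Si](C(C)C)(C(C)C)C(C)C | intermediate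
13 | (2R)-6,3',5'-triprenyl-5,7,4'-tris(triisopropylsilyloxy)flavanone | CC(C)=CCc1cc([C@H]2CC(=O)c3c(cc(O[Si](C(C)C)(C(C)C)C(C)C)c(CC=C(C)C)c3O[Si](C(C)C)(C(C)C)C(C)C)O2)cc(CC=C(C)C)c1O[Si](C(C)C)(C(C)C)C(C)C | intermediate
14 | (2R)-5,7,4'-trihydroxy-6,3',5'-triprenylflavanone (CNP0268011.1) | CC(C)=CCc1cc([C@H]2CC(=O)c3c(cc(O)c(CC=C(C)C)c3O)O2)cc(CC=C(C)C)c1O | target

**Total step count:** 10
**Longest linear sequence:** 8 steps (5 → 6 → 7 → 8 → 9 → 10 → 12 → 13 → 14; steps 3 to 10)

**Steps most likely to fail**

1. Step 9. The carbenoid may be diverted to an oxonium ylide at O1 with Stevens benzyl migration, giving a five-membered ring instead of ring C, or the catalyst may discriminate poorly between the two enantiotopic benzylic hydrogens. The fallback leaves carbene chemistry altogether and sets out from ketone 4 and aldehyde 7. A Claisen–Schmidt-type aldol condensation (LiN(SiMe3)2, 3.3 equiv, THF, −78 °C to rt, dehydration on mildly acidic work-up) should give the chalcone (E)-1-[2,6-dihydroxy-3-prenyl-4-(triisopropylsilyloxy)phenyl]-3-[3,5-diprenyl-4-(triisopropylsilyloxy)phenyl]prop-2-en-1-one F1. An intramolecular oxa-Michael addition of the ring A hydroxyl remote from the prenyl group, catalysed by a cinchona-alkaloid-derived bifunctional thiourea whose pseudoenantiomer is chosen for 2R, should then give (2R)-5-hydroxy-6,3',5'-triprenyl-7,4'-bis(triisopropylsilyloxy)flavanone F2. Any 8-prenyl regioisomer or minor enantiomer would be removed by chromatography, on a chiral stationary phase if needed. The HF·pyridine conditions of step 10 remove the two silyl groups and rejoin the route at 14.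

2. Step 6. Site selection between the two ortho hydroxyls of 4 may be poor (etherification next to the prenyl group), or the electron-rich benzylic electrophile may alkylate ring A at carbon. The fallback fixes the regiochemistry by construction and sets out from 1 and 8. Selective para silylation of 1 (TIPSCl, imidazole, DMF, 0 °C) gives the symmetric 1-[2,6-dihydroxy-4-(triisopropylsilyloxy)phenyl]ethanone F3. Mitsunobu etherification with 8 (PPh3, DIAD, THF), where the two hydroxyls are equivalent, gives 1-{2-hydroxy-4-(triisopropylsilyloxy)-6-[3,5-diprenyl-4-(triisopropylsilyloxy)benzyloxy]phenyl}ethanone F4. Copper-catalysed O-alkylation of the remaining hydroxyl with 2-methylbut-3-yn-2-yl trifluoroacetate (DBU, CuCl2 cat., MeCN, 0 °C) gives the 1,1-dimethylpropargyl ether 1-{2-(2-methylbut-3-yn-2-yloxy)-4-(triisopropylsilyloxy)-6-[3,5-diprenyl-4-(triisopropylsilyloxy)benzyloxy]phenyl}ethanone F5. Semihydrogenation (H2, Pd/CaCO3 poisoned with Pb(OAc)2, quinoline) gives the 1,1-dimethylallyl ether 1-{2-(2-methylbut-3-en-2-yloxy)-4-(triisopropylsilyloxy)-6-[3,5-diprenyl-4-(triisopropylsilyloxy)benzyloxy]phenyl}ethanone F6. Thermal aromatic Claisen rearrangement (N,N-diethylaniline, about 130 °C) delivers the prenyl group to the only free ortho carbon and rejoins the route at 9.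

3. Step 3. The twofold alkylation may stall at the mono-prenyl stage or drift to O-prenylation, leaving little of the 3,5-diprenyl product. The fallback replaces phenoxide alkylation by cross-coupling and sets out from 5. Twofold ortho iodination (I2, KI, aq NaHCO3) gives 4-hydroxy-3,5-diiodobenzaldehyde F7. Twofold Stille coupling with tributyl(3-methylbut-2-enyl)stannane (Pd(PPh3)4, DMF, 90 °C), which joins the allyl unit mainly at its tin-bearing carbon, rejoins the route at 6.

**Further compounds**
F1 | step 9 | (E)-1-[2,6-dihydroxy-3-prenyl-4-(triisopropylsilyloxy)phenyl]-3-[3,5-diprenyl-4-(triisopropylsilyloxy)phenyl]prop-2-en-1-one | O=C(/C=C/c1cc(CC=C(C)C)c(O[Si](C(C)C)(C(C)C)C(C)C)c(CC=C(C)C)c1)c1c(O)cc(O[Si](C(C)C)(C(C)C)C(C)C)c(CC=C(C)C)c1O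
F2 | step 9 | (2R)-5-hydroxy-6,3',5'-triprenyl-7,4'-bis(triisopropylsilyloxy)flavanone | CC(C)=CCc1cc([C@H]2CC(=O)c3c(cc(O[Si](C(C)C)(C(C)C)C(C)C)c(CC=C(C)C)c3O)O2)cc(CC=C(C)C)c1O[Si](C(C)C)(C(C)C)C(C)C
F3 | step 6 | 1-[2,6-dihydroxy-4-(triisopropylsilyloxy)phenyl]ethanone | CC(=O)c1c(O)cc(O[Si](C(C)C)(C(C)C)C(C)C)cc1O
F4 | step 6 | 1-{2-hydroxy-4-(triisopropylsilyloxy)-6-[3,5-diprenyl-4-(triisopropylsilyloxy)benzyloxy]phenyl}ethanone | CC(=O)c1c(OCc2cc(CC=C(C)C)c(O[Si](C(C)C)(C(C)C)C(C)C)c(CC=C(C)C)c2)cc(O[Si](C(C)C)(C(C)C)C(C)C)cc1O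
F5 | step 6 | 1-{2-(2-methylbut-3-yn-2-yloxy)-4-(triisopropylsilyloxy)-6-[3,5-diprenyl-4-(triisopropylsilyloxy)benzyloxy]phenyl}ethanone | CC(=O)c1c(OCc2cc(CC=C(C)C)c(O[Si](C(C)C)(C(C)C)C(C)C)c(CC=C(C)C)c2)cc(O[Si](C(C)C)(C(C)C)C(C)C)cc1OC(C)(C)C#C
F6 | step 6 | 1-{2-(2-methylbut-3-en-2-yloxy)-4-(triisopropylsilyloxy)-6-[3,5-diprenyl-4-(triisopropylsilyloxy)benzyloxy]phenyl}ethanone | CC(=O)c1c(OCc2cc(CC=C(C)C)c(O[Si](C(C)C)(C(C)C)C(C)C)c(CC=C(C)C)c2)cc(O[Si](C(C)C)(C(C)C)C(C)C)cc1OC(C)(C)C=C
F7 | step 3 | 4-hydroxy-3,5-diiodobenzaldehyde | O=Cc1cc(I)c(O)c(I)c1
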